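## Analysis of the target

The target (24) is a flavone, a 2-aryl-4H-chromen-4-one built from three rings. Ring A carries hydroxyls at C5 and C7 and a prenyl group at C8. Ring C, the pyranone, carries a methoxy group at C3. Ring B, attached at C2, is a catechol (3'-OH, 4'-OH) with a second prenyl group at C5'. There is no stereocentre, so the problem is one of position, not configuration.

Each prenyl group is an electron-rich trisubstituted alkene ortho to a phenol. Acid can close it onto that phenol to give a 2,2-dimethylchroman, and electrophilic halogen or peracid attacks it. The catechol is easily oxidised. The C3 methyl ether must survive while four phenols are set free, which rules out aryl methyl ethers as the final protecting groups.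

The hard part is regiochemistry. C6 and C8 of ring A are both activated CH positions flanked by oxygen, so direct prenylation or halogenation of a 5,7-dioxygenated flavone gives mixtures. On ring B the prenyl group must sit at C5' and not at C2'.

The route rests on the aryl ether bond O1–C8a of ring C and on its neighbour C8. A ring A building block with bromine on both carbons lets one bromide be replaced by O1 in the ring closure, while the other stays at exactly the carbon that needs the prenyl group. C6 is never functionalised.

## Retrosynthetic reasoning

Positions follow flavone numbering (O1, C2 to C8a, ring B primed); C1'' is the benzylic carbon of the C8 prenyl group.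

**24 from 23.** The last operation only cuts four O–CH2OMe bonds of the tetrakis(methoxymethyl) ether 23. Methoxymethyl ethers are chosen because they withstand organolithium, enolate, carbonate and palladium chemistry and fall to dilute acid, which leaves the C3 methyl ether alone. The forward step has to cleave four acetals faster than acid adds the phenols across the prenyl alkenes.

**23 from 21 and 22.** The C8–C1'' bond is cut to the 8-bromochromone 21 and the prenyl stannane 22. Cutting here places the ring A prenyl group by the position of a halogen and not by the electronics of ring A. The forward cross-coupling has to engage a hindered, electron-rich aryl bromide and deliver the linear prenyl isomer.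

**21 from 20.** Ring C is opened at O1–C8a, which leads to the 2-methoxy-1,3-diketone 20 with bromine at both C8a and C8. This bond is chosen because its formation needs only an enolate oxygen and an ortho halide, and a 1,3-diketone is already at the chromone oxidation level. The forward step must make one of two aryl bromides react and must arylate oxygen, not carbon.

**20 from 19, and 19 from 17 and 6.** The bond between the methoxy-bearing carbon (the future C3) and the ring A carbonyl carbon (the future C4) is cut. The forward direction is an aldol addition of the ring B α-methoxy ketone 17 to the ring A aldehyde 6, followed by oxidation of the β-hydroxy ketone 19. An aldehyde is used because a doubly ortho-substituted ring A ester would be a poor acylating agent, while the aldehyde is reactive and cannot enolise. The two stereocentres of 19 need no control, since both disappear on the way to 21.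

**6 from 5, 4, 3 and 1.** The ring A aldehyde goes back to the symmetrical 1-bromo-3,5-dimethoxybenzene 1. The bromine of 1 becomes the C8a bromide, a formyl group is placed next to it (3), and a second bromine is placed on its other side (4). Both substitutions are directed by the two methoxy groups to positions para to one and ortho to the other. Methyl ethers carry the ring through the electrophilic steps and are then exchanged for methoxymethyl ethers via the diol 5, because they could not be removed at the end without touching the C3 methoxy group.

**17 from 13 and 15, and 15 from 14.** The aryl–carbonyl bond of 17 is cut to the aryllithium 16, made from bromide 13, and the Weinreb amide 15 of methoxyacetic acid, which comes from the acid chloride 14. The amide brings the complete MeO–CH2–C(=O) unit in one piece and stops the addition at the ketone.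

**13 from 12, 10, 9, 7 and 8.** Ring B is traced to 4-bromophenol 7. Its bromine blocks the para position and later becomes the point of attachment to the carbonyl. The phenol directs the prenyl group from 8 into one ortho position (9) and a formyl group into the other (10). Aryl migration to oxygen then turns the formyl group into the second hydroxyl (12), and protection gives 13. The 3',4',5' pattern therefore follows from the ortho directing power of one phenol.

## Alternatives that were turned down

**Alternative 1: both prenyl groups by sigmatropic shifts.** The C8–C1'' and C5'–C1''' bonds are traced back to two aryl allyl ethers in A2, 3-methoxy-7,3'-bis(methoxymethoxy)-5-prenyloxy-4'-(1,1-dimethylallyloxy)flavone. Heating A2 with Eu(fod)3, tris(6,6,7,7,8,8,8-heptafluoro-2,2-dimethyl-3,5-octanedionato)europium, would send the 5-O-prenyl group to C6 by a Claisen shift and on to C8 by a Cope shift, and the 4'-O-(1,1-dimethylallyl) group to C5' by an ortho-Claisen shift. The product is A1, 5,4'-dihydroxy-3-methoxy-7,3'-bis(methoxymethoxy)-8,5'-diprenylflavone.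

- For it: two C–C bonds form in one operation without tin, palladium or halogen, and the flavone core can come from short classical chemistry. On atom economy and end-game length it is stronger than the chosen route.
- Against it: A2 needs all four phenols told apart, with the least nucleophilic, chelated 5-OH prenylated and the 4'-OH carrying a tertiary ether that simple alkylation cannot install.
- Against it: the C8 position is reached only if the Cope shift of the C6 intermediate outruns its enolisation, so C8 over C6 is a kinetic outcome, not a structural one.
- Against it: the tertiary allyl ether can ionise under the Lewis acid and be lost, and the freed 5-OH and 4'-OH sit next to new prenyl groups in a hot Lewis-acidic medium.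
- In its place the chosen route offers positional certainty: C5' is fixed by the ortho pattern of one phenol and C8 by a bromide.

**Alternative 2: ring A by benzannulation onto a pyranone.** Ring A is built last from the pyranonyl diazo ketone A4, 6-(2-diazo-5-methylhex-4-enoyl)-3-methoxy-2-[3,4-bis(methoxymethoxy)-5-prenylphenyl]-4H-pyran-4-one, and (triisopropylsilyloxy)acetylene A5. Irradiation would trigger a Wolff rearrangement to a vinylketene, cycloaddition with A5, ring opening and 6π electrocyclisation. This forms C8–C8a, C7–C8, C5–C6 and C4a–C5 and gives A3, 5-hydroxy-3-methoxy-7-(triisopropylsilyloxy)-8-prenyl-2-[3,4-bis(methoxymethoxy)-5-prenylphenyl]chromen-4-one.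

- For it: four bonds and ring A form in one step, and the mechanism dictates every ring A substituent (C5-OH from the ketene carbonyl, C7-O from the alkyne, the prenyl group from the diazo carbon). The C5 and C7 oxygens arrive already differentiated. In bonds made per step it is clearly stronger than the chosen route.
- Against it: A4 is a long way from simple building blocks, since it needs a 2-aryl-3-methoxy-4-pyranone with a carboxyl-derived side chain at C6 and a substituted diazo ketone.
- Against it: the diazo carbon carries a CH2 group, so 1,2-hydrogen shift competes with the Wolff rearrangement, and the carbene and ketene are generated near two prenyl alkenes.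
- Against it: the 4-pyranone chromophore is itself photoreactive, and A5 is sensitive.
- In its place the chosen route makes only one bond in its key step, but its precursor comes from standard reactions and the key step has close precedent.

**Alternative 3: ring C closed at C4–C4a by Parham acylation.** The C4–C4a bond is cut to the aryl iodide A7, methyl (E)-3-[2-iodo-3,5-bis(methoxymethoxy)-6-prenylphenoxy]-2-methoxy-3-[3,4-bis(methoxymethoxy)-5-prenylphenyl]prop-2-enoate. Iodine–magnesium exchange with iPrMgCl·LiCl would give an arylmagnesium that attacks the tethered methyl ester and closes ring C to A6, which is identical with 23.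

- For it: the exchange is fast and tolerates esters and acetals, the chromone product is too poor an electrophile for a second addition, and both prenyl groups are already in place. No late coupling at a hindered bromide is needed, so its end game is shorter and safer than that of the chosen route.
- Against it: the difficulty moves into A7. Its ring A phenol is pentasubstituted and requires three phloroglucinol oxygens differentiated plus regiocontrolled prenylation and iodination, so the C6/C8 question is postponed and not removed.
- Against it: the tetrasubstituted β-aryloxy acrylate must be formed with a hindered phenol and with the ester cis to the aryloxy group.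
- Against it: the doubly ortho-substituted, electron-rich arylmagnesium may form slowly, and the acrylate can instead lose phenoxide by addition–elimination.
- In its place the chosen route takes ring A from a symmetrical commercial arene in four steps and joins the halves by an aldol reaction.

Key step: step 13

Assumption: the stannane 22 and the small reagents are bought, and 20 is drawn as the diketo tautomer although it is expected to be largely enolised.

## Route

**Step 1**
Reactants: 1 1-bromo-3,5-dimethoxybenzene
Product: 3 2-bromo-4,6-dimethoxybenzaldehyde, via aryl iminium dichlorophosphate 2 (not isolated)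
Conditions: POCl3, DMF, 0 °C to 90 °C; then H2O
Reagents that add atoms: N,N-dimethylformamide, CN(C)C=O; water, O
Why: Vilsmeier–Haack formylation; the chloroiminium ion attacks the carbon next to bromine, which is para to one methoxy group and ortho to the other, because the position between the two methoxy groups is shielded, and hydrolysis of iminium salt 2 gives the aldehyde.

**Step 2**
Reactants: 3 2-bromo-4,6-dimethoxybenzaldehyde
Product: 4 2,3-dibromo-4,6-dimethoxybenzaldehyde
Conditions: N-bromosuccinimide, MeCN, 0 °C to rt
Reagents that add atoms: N-bromosuccinimide, O=C1CCC(=O)N1Br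
Why: Electrophilic aromatic bromination; C3 is para to the C6 methoxy and ortho to the C4 methoxy group, the kind of position that 5-substituted 1,3-dimethoxybenzenes brominate in preference to the carbon between the two ethers, and the aldehyde is meta to both open positions and does not discriminate.

**Step 3**
Reactants: 4 2,3-dibromo-4,6-dimethoxybenzaldehyde
Product: 5 2,3-dibromo-4,6-dihydroxybenzaldehyde
Conditions: BBr3, CH2Cl2, −78 °C to rt; then H2O
Reagents that add atoms: none
Why: Lewis-acid cleavage of both aryl methyl ethers by BBr3; the C–Br bonds are inert and the aldehyde is recovered on aqueous work-up.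

**Step 4**
Reactants: 5 2,3-dibromo-4,6-dihydroxybenzaldehyde
Product: 6 2,3-dibromo-4,6-bis(methoxymethoxy)benzaldehyde
Conditions: NaH, MOMCl, DMF, 0 °C to rt
Reagents that add atoms: chloromethyl methyl ether, COCCl
Why: O-alkylation of the two phenoxides (Williamson-type acetal ether formation); NaH is used so that the phenol hydrogen-bonded to the aldehyde is also deprotonated and protected.

**Step 5**
Reactants: 7 4-bromophenol; 8 prenyl bromide (1-bromo-3-methylbut-2-ene)
Product: 9 4-bromo-2-(3-methylbut-2-en-1-yl)phenol
Conditions: NaH, toluene, 0 °C to rt
Reagents that add atoms: none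
Why: ortho-Selective C-alkylation of a sodium phenoxide in a non-polar solvent, where the tight ion pair reacts through the ortho carbon at the primary allylic bromide; the para position is blocked by bromine, and O-alkylation is the competing path.

**Step 6**
Reactants: 9 4-bromo-2-(3-methylbut-2-en-1-yl)phenol
Product: 10 5-bromo-2-hydroxy-3-(3-methylbut-2-en-1-yl)benzaldehyde
Conditions: MgCl2, Et3N, (CH2O)n, MeCN, reflux
Reagents that add atoms: paraformaldehyde (formaldehyde), C=O
Why: Magnesium-mediated ortho-formylation of phenols (Casnati–Skattebøl); the magnesium phenoxide delivers formaldehyde to the only free ortho carbon and a second formaldehyde oxidises the benzylic alkoxide by hydride transfer, which leaves the alkene and the aryl bromide untouched.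

**Step 7**
Reactants: 10 5-bromo-2-hydroxy-3-(3-methylbut-2-en-1-yl)benzaldehyde
Product: 12 5-bromo-3-(3-methylbut-2-en-1-yl)benzene-1,2-diol, via aryl formate 11 (not isolated)
Conditions: 30% H2O2, NaOH, THF–H2O, 0 °C to rt; then dilute HCl to pH 4
Reagents that add atoms: hydrogen peroxide, OO
Why: Dakin oxidation; hydroperoxide adds to the aldehyde, the electron-rich aryl group migrates to oxygen to give formate 11, which is saponified in the same flask, and alkaline peroxide does not epoxidise an unactivated trisubstituted alkene.

**Step 8**
Reactants: 12 5-bromo-3-(3-methylbut-2-en-1-yl)benzene-1,2-diol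
Product: 13 5-bromo-1,2-bis(methoxymethoxy)-3-(3-methylbut-2-en-1-yl)benzene
Conditions: MOMCl, iPr2NEt, CH2Cl2, 0 °C to rt
Reagents that add atoms: chloromethyl methyl ether, COCCl
Why: O-alkylation of both catechol hydroxyls under amine base (methoxymethyl ether formation); this removes the acidic protons before the organolithium step.

**Step 9**
Reactants: 14 methoxyacetyl chloride
Product: 15 N,2-dimethoxy-N-methylacetamide
Conditions: MeNH(OMe)·HCl, Et3N, CH2Cl2, 0 °C to rt
Reagents that add atoms: N,O-dimethylhydroxylamine hydrochloride, CNOC.Cl
Why: Acylation of N,O-dimethylhydroxylamine by the acid chloride (Weinreb amide formation).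

**Step 10**
Reactants: 13 5-bromo-1,2-bis(methoxymethoxy)-3-(3-methylbut-2-en-1-yl)benzene; 15 N,2-dimethoxy-N-methylacetamide
Product: 17 1-[3,4-bis(methoxymethoxy)-5-(3-methylbut-2-en-1-yl)phenyl]-2-methoxyethan-1-one, via aryllithium 16 (not isolated)
Conditions: n-BuLi, THF, −78 °C; then 15, −78 °C to −40 °C; aq NH4Cl
Reagents that add atoms: none
Why: Bromine–lithium exchange gives aryllithium 16, which adds once to the Weinreb amide because the chelated tetrahedral adduct holds until work-up (Weinreb ketone synthesis); exchange at −78 °C is much faster than ortho-lithiation next to the acetal ethers or deprotonation of the benzylic allylic CH2.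

**Step 11**
Reactants: 17 1-[3,4-bis(methoxymethoxy)-5-(3-methylbut-2-en-1-yl)phenyl]-2-methoxyethan-1-one; 6 2,3-dibromo-4,6-bis(methoxymethoxy)benzaldehyde
Product: 19 3-[2,3-dibromo-4,6-bis(methoxymethoxy)phenyl]-3-hydroxy-2-methoxy-1-[3,4-bis(methoxymethoxy)-5-(3-methylbut-2-en-1-yl)phenyl]propan-1-one (racemic syn/anti mixture), via lithium enolate 18 (not isolated)
Conditions: LiN(SiMe3)2, THF, −78 °C; then 6, −78 °C; aq NH4Cl at −78 °C
Reagents that add atoms: none
Why: Directed aldol addition of the preformed lithium enolate 18 to the non-enolisable aldehyde 6; two stereocentres form without control, which does not matter because both are lost in steps 12 and 13, and the cold quench prevents retro-aldol cleavage.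

**Step 12**
Reactants: 19 the β-hydroxy ketone
Product: 20 1-[2,3-dibromo-4,6-bis(methoxymethoxy)phenyl]-2-methoxy-3-[3,4-bis(methoxymethoxy)-5-(3-methylbut-2-en-1-yl)phenyl]propane-1,3-dione (racemic)
Conditions: Dess–Martin periodinane, NaHCO3, CH2Cl2, 0 °C to rt
Reagents that add atoms: none
Why: Dess–Martin oxidation of the secondary benzylic alcohol gives the 2-methoxy-1,3-diketone; the periodinane tolerates the alkene, the aryl bromides and the acetal ethers, and the buffer keeps the medium neutral.

**Step 13**
Reactants: 20 the 2-methoxy-1,3-diketone
Product: 21 8-bromo-3-methoxy-5,7-bis(methoxymethoxy)-2-[3,4-bis(methoxymethoxy)-5-(3-methylbut-2-en-1-yl)phenyl]-4H-chromen-4-one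
Conditions: CuI (10 mol%), 1,10-phenanthroline (20 mol%), Cs2CO3, DMF, 90 °C, degassed
Reagents that add atoms: none
Why: Cs2CO3 removes the acidic hydrogen between the two carbonyls of 20, and the diketonate binds monovalent copper carried by 1,10-phenanthroline. The copper centre, held next to C8a by the enolate oxygen on the ring B side, inserts into the C8a–Br bond to give a trivalent aryl copper species (or its concerted equivalent), and C–O reductive elimination forms O1–C8a and returns monovalent copper. The closest known reaction type is the copper-catalysed intramolecular O-arylation of 1-(2-haloaryl)-1,3-diketones to chromones and flavones, an Ullmann-type etherification with an enolate as the oxygen nucleophile. Ring C closes as a six-membered ring by attack of the enolate oxygen on an sp2 carbon with the leaving bromide outside the new ring (a 6-exo closure at an arene carbon, through a seven-membered copper chelate), directly at the chromone oxidation level. No stereocentre is created, and the racemic sp3 carbon of 20 becomes the sp2 carbon C3. The step needs site selectivity between two aryl bromides and O- over C-arylation: only the C8a bromide is within reach of the tethered enolate oxygen, it is ortho to the ketone and meta to both ether donors whereas the C8 bromide is ortho and para to them, and attack through carbon or through the other carbonyl oxygen would have to close a four-membered ring. The same geometry and activation also permit an addition–elimination pathway at C8a, which leads to the same product.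

**Step 14**
Reactants: 21 the 8-bromochromone; 22 tributyl(3-methylbut-2-en-1-yl)stannane
Product: 23 3-methoxy-5,7-bis(methoxymethoxy)-8-(3-methylbut-2-en-1-yl)-2-[3,4-bis(methoxymethoxy)-5-(3-methylbut-2-en-1-yl)phenyl]-4H-chromen-4-one
Conditions: Pd(PPh3)4 (10 mol%), DMF, 100 °C, degassed
Reagents that add atoms: none
Why: Stille cross-coupling; zerovalent palladium inserts into the C8–Br bond, the allylic stannane transmetalates, and reductive elimination forms C8–C1''. The linear isomer is expected because the prenyl palladium intermediate couples at its less hindered primary terminus.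

**Step 15**
Reactants: 23 the tetrakis(methoxymethyl) ether
Product: 24 5,7,3',4'-tetrahydroxy-3-methoxy-8,5'-diprenylflavone (target)
Conditions: 3 M aq HCl, MeOH, 50 °C
Reagents that add atoms: none
Why: Acid-catalysed solvolysis of the four acetal ethers in methanol, which traps the methoxymethyl cation as its dimethyl acetal; the C3 methyl ether is inert, and dilute acid at moderate temperature is chosen because acetal cleavage is faster than protonation of the prenyl alkenes.

## Compound list

1 | 1-bromo-3,5-dimethoxybenzene | COc1cc(Br)cc(OC)c1 | starting material
2 | N-[(2-bromo-4,6-dimethoxyphenyl)methylidene]-N-methylmethanaminium dichlorophosphate | C[N+](C)=Cc1c(Br)cc(OC)cc1OC.[O-]P(=O)(Cl)Cl | intermediate (not isolated)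
3 | 2-bromo-4,6-dimethoxybenzaldehyde | COc1cc(OC)c(C=O)c(Br)c1 | intermediate
4 | 2,3-dibromo-4,6-dimethoxybenzaldehyde | COc1cc(OC)c(C=O)c(Br)c1Br | intermediate
5 | 2,3-dibromo-4,6-dihydroxybenzaldehyde | Oc1cc(O)c(C=O)c(Br)c1Br | intermediate
6 | 2,3-dibromo-4,6-bis(methoxymethoxy)benzaldehyde | COCOc1cc(OCOC)c(C=O)c(Br)c1Br | intermediate
7 | 4-bromophenol | Oc1ccc(Br)cc1 | starting material
8 | prenyl bromide (1-bromo-3-methylbut-2-ene) | CC(C)=CCBr | starting material
9 | 4-bromo-2-(3-methylbut-2-en-1-yl)phenol | CC(C)=CCc1cc(Br)ccc1O | intermediate
10 | 5-bromo-2-hydroxy-3-(3-methylbut-2-en-1-yl)benzaldehyde | CC(C)=CCc1cc(Br)cc(C=O)c1O | intermediate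
11 | 5-bromo-2-hydroxy-3-(3-methylbut-2-en-1-yl)phenyl formate | CC(C)=CCc1cc(Br)cc(OC=O)c1O | intermediate (not isolated)
12 | 5-bromo-3-(3-methylbut-2-en-1-yl)benzene-1,2-diol | CC(C)=CCc1cc(Br)cc(O)c1O | intermediate
13 | 5-bromo-1,2-bis(methoxymethoxy)-3-(3-methylbut-2-en-1-yl)benzene | COCOc1cc(Br)cc(CC=C(C)C)c1OCOC | intermediate
14 | methoxyacetyl chloride | COCC(=O)Cl | starting material
15 | N,2-dimethoxy-N-methylacetamide | COCC(=O)N(C)OC | intermediate
16 | [3,4-bis(methoxymethoxy)-5-(3-methylbut-2-en-1-yl)phenyl]lithium | [Li]c1cc(OCOC)c(OCOC)c(CC=C(C)C)c1 | intermediate (not isolated)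
17 | 1-[3,4-bis(methoxymethoxy)-5-(3-methylbut-2-en-1-yl)phenyl]-2-methoxyethan-1-one | COCC(=O)c1cc(OCOC)c(OCOC)c(CC=C(C)C)c1 | intermediate
18 | lithium (Z)-enolate of 17 (Z expected from chelation; geometry of no consequence) | [Li]O/C(=C\OC)c1cc(OCOC)c(OCOC)c(CC=C(C)C)c1 | intermediate (not isolated)
19 | 3-[2,3-dibromo-4,6-bis(methoxymethoxy)phenyl]-3-hydroxy-2-methoxy-1-[3,4-bis(methoxymethoxy)-5-(3-methylbut-2-en-1-yl)phenyl]propan-1-one, all four stereoisomers | COCOc1cc(OCOC)c(Br)c(Br)c1C(O)C(OC)C(=O)c1cc(OCOC)c(OCOC)c(CC=C(C)C)c1 | intermediate
20 | 1-[2,3-dibromo-4,6-bis(methoxymethoxy)phenyl]-2-methoxy-3-[3,4-bis(methoxymethoxy)-5-(3-methylbut-2-en-1-yl)phenyl]propane-1,3-dione, racemic | COCOc1cc(OCOC)c(Br)c(Br)c1C(=O)C(OC)C(=O)c1cc(OCOC)c(OCOC)c(CC=C(C)C)c1 | intermediate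
21 | 8-bromo-3-methoxy-5,7-bis(methoxymethoxy)-2-[3,4-bis(methoxymethoxy)-5-(3-methylbut-2-en-1-yl)phenyl]-4H-chromen-4-one | COc1c(-c2cc(OCOC)c(OCOC)c(CC=C(C)C)c2)oc2c(Br)c(OCOC)cc(OCOC)c2c1=O | intermediate
22 | tributyl(3-methylbut-2-en-1-yl)stannane | CCCC[Sn](CCCC)(CCCC)CC=C(C)C | starting material
23 | 3-methoxy-5,7-bis(methoxymethoxy)-8-(3-methylbut-2-en-1-yl)-2-[3,4-bis(methoxymethoxy)-5-(3-methylbut-2-en-1-yl)phenyl]-4H-chromen-4-one | COc1c(-c2cc(OCOC)c(OCOC)c(CC=C(C)C)c2)oc2c(CC=C(C)C)c(OCOC)cc(OCOC)c2c1=O | intermediate
24 | 5,7,3',4'-tetrahydroxy-3-methoxy-8,5'-diprenylflavone | COc1c(-c2cc(O)c(O)c(CC=C(C)C)c2)oc2c(CC=C(C)C)c(O)cc(O)c2c1=O | target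

## Step count and least certain steps

Total: 15 steps. Longest linear sequence: 10 steps (steps 5, 6, 7, 8, 10, 11, 12, 13, 14, 15, from 4-bromophenol 7).

**Step 13 (key step).** The most likely failure is carbonate-induced retro-Claisen cleavage of the crowded, twisted diketone while oxidative addition at the doubly flanked C8a–Br bond is slow. The second risk is copper insertion at the C8 bromide with loss of that halogen.

The fallback moves the ring closure from copper catalysis to metal-free addition–elimination at a C8a fluoride. It sets out from ketone 17 (through enolate 18) and comes back at 21. Commercial 1-fluoro-3,5-dimethoxybenzene F1 would be taken through the operations of steps 1 to 4: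
- Vilsmeier formylation to 2-fluoro-4,6-dimethoxybenzaldehyde F2;
- bromination with N-bromosuccinimide to 3-bromo-2-fluoro-4,6-dimethoxybenzaldehyde F3;
- BBr3 demethylation to 3-bromo-2-fluoro-4,6-dihydroxybenzaldehyde F4;
- protection with MOMCl and NaH to 3-bromo-2-fluoro-4,6-bis(methoxymethoxy)benzaldehyde F5.

Aldol addition of 18 to F5 would give the fluoro aldol adduct F6, and Dess–Martin oxidation the fluoro diketone F7. K2CO3 in DMF at 40 to 60 °C would then close ring C by intramolecular SNAr. The fluoride is ortho to the ketone and is displaced by the enolate oxygen, while the C8 bromide cannot react, so 21 results at a temperature below that of diketone cleavage.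

**Step 14.** Oxidative addition at an aryl bromide that is ortho, ortho and para to three oxygen donors may be slow, so protodebromination can compete. Allylic transposition at palladium can also deliver the branched 1,1-dimethylallyl isomer.

The fallback separates C–C bond formation from the choice of alkene. It sets out from 21 and comes back at 23. Stille coupling of 21 with allyltributylstannane and Pd(PPh3)4 in DMF at 100 °C would give the 8-allyl chromone F8, for which no regiochemical question exists. Cross-metathesis of F8 with excess 2-methyl-2-butene and the second-generation Grubbs catalyst in CH2Cl2 at 40 °C would convert the allyl group into the prenyl group. The ring B prenyl group only undergoes degenerate exchange.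

**Step 15.** Acid may add the C7 and C4' hydroxyls across the neighbouring prenyl alkenes (chroman formation), or hydrate the alkenes, before the last acetal is cleaved.

The fallback replaces Brønsted-acid solvolysis by protecting-group exchange and fluoride cleavage. It sets out from 23 and comes back at 24. Et3SiOTf with 2,2'-bipyridyl in MeCN at 0 °C would exchange each aryl methoxymethyl ether for a triethylsilyl ether under buffered conditions, giving the tetrakis(triethylsilyl) ether F9. Bu4NF buffered with AcOH in THF at 0 °C would then free the four phenols without strong acid.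

**Step 5.** O-Alkylation and double alkylation compete with ortho C-alkylation, and the product can cyclise to a chroman if the work-up is acidic.

The fallback reaches the same phenol by a sigmatropic route. It sets out from 7 and comes back at 9.
- Alkylation of 7 with 3-chloro-3-methylbut-1-yne (K2CO3, KI, catalytic CuI, acetone, reflux) would give the propargyl ether 1-bromo-4-[(2-methylbut-3-yn-2-yl)oxy]benzene F10.
- Semi-hydrogenation over Pd/CaCO3 poisoned with Pb(OAc)2, with quinoline, would give the allyl ether 1-bromo-4-[(2-methylbut-3-en-2-yl)oxy]benzene F11.
- Heating F11 in xylene would bring about the aromatic Claisen rearrangement, which delivers the linear prenyl group to the ortho carbon only.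

**Step 2.** Bromination may occur in part at C5, between the two methoxy groups, or go on to a tribromide.

The fallback reverses the order of the two substitutions. It sets out from 1 and comes back at 4. Bromination of 1 with N-bromosuccinimide in MeCN would give 1,2-dibromo-3,5-dimethoxybenzene F12, a substitution pattern typical of 5-substituted 1,3-dimethoxybenzenes. Rieche formylation of F12 with Cl2CHOMe and TiCl4 in CH2Cl2 at 0 °C would then place the aldehyde at the carbon para to one methoxy group and ortho to the other, next to bromine, the same kind of position that step 1 selects on 1.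

## Further compounds

F1 | step 13 | 1-fluoro-3,5-dimethoxybenzene | COc1cc(F)cc(OC)c1
F2 | step 13 | 2-fluoro-4,6-dimethoxybenzaldehyde | COc1cc(OC)c(C=O)c(F)c1
F3 | step 13 | 3-bromo-2-fluoro-4,6-dimethoxybenzaldehyde | COc1cc(OC)c(C=O)c(F)c1Br
F4 | step 13 | 3-bromo-2-fluoro-4,6-dihydroxybenzaldehyde | Oc1cc(O)c(C=O)c(F)c1Br
F5 | step 13 | 3-bromo-2-fluoro-4,6-bis(methoxymethoxy)benzaldehyde | COCOc1cc(OCOC)c(C=O)c(F)c1Br
F6 | step 13 | 3-[3-bromo-2-fluoro-4,6-bis(methoxymethoxy)phenyl]-3-hydroxy-2-methoxy-1-[3,4-bis(methoxymethoxy)-5-(3-methylbut-2-en-1-yl)phenyl]propan-1-one, all four stereoisomers | COCOc1cc(OCOC)c(Br)c(F)c1C(O)C(OC)C(=O)c1cc(OCOC)c(OCOC)c(CC=C(C)C)c1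
F7 | step 13 | 1-[3-bromo-2-fluoro-4,6-bis(methoxymethoxy)phenyl]-2-methoxy-3-[3,4-bis(methoxymethoxy)-5-(3-methylbut-2-en-1-yl)phenyl]propane-1,3-dione, racemic | COCOc1cc(OCOC)c(Br)c(F)c1C(=O)C(OC)C(=O)c1cc(OCOC)c(OCOC)c(CC=C(C)C)c1
F8 | step 14 | 3-methoxy-5,7-bis(methoxymethoxy)-8-(prop-2-en-1-yl)-2-[3,4-bis(methoxymethoxy)-5-(3-methylbut-2-en-1-yl)phenyl]-4H-chromen-4-one | COc1c(-c2cc(OCOC)c(OCOC)c(CC=C(C)C)c2)oc2c(CC=C)c(OCOC)cc(OCOC)c2c1=O
F9 | step 15 | 3-methoxy-8-(3-methylbut-2-en-1-yl)-5,7-bis(triethylsilyloxy)-2-[3,4-bis(triethylsilyloxy)-5-(3-methylbut-2-en-1-yl)phenyl]-4H-chromen-4-one | COc1c(-c2cc(O[Si](CC)(CC)CC)c(O[Si](CC)(CC)CC)c(CC=C(C)C)c2)oc2c(CC=C(C)C)c(O[Si](CC)(CC)CC)cc(O[Si](CC)(CC)CC)c2c1=O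
F10 | step 5 | 1-bromo-4-[(2-methylbut-3-yn-2-yl)oxy]benzene | C#CC(C)(C)Oc1ccc(Br)cc1
F11 | step 5 | 1-bromo-4-[(2-methylbut-3-en-2-yl)oxy]benzene | C=CC(C)(C)Oc1ccc(Br)cc1
F12 | step 2 | 1,2-dibromo-3,5-dimethoxybenzene | COc1cc(OC)c(Br)c(Br)c1
A1 | alternative 1 | 5,4'-dihydroxy-3-methoxy-7,3'-bis(methoxymethoxy)-8,5'-diprenylflavone | COc1c(-c2cc(OCOC)c(O)c(CC=C(C)C)c2)oc2c(CC=C(C)C)c(OCOC)cc(O)c2c1=O
A2 | alternative 1 | 3-methoxy-7,3'-bis(methoxymethoxy)-5-prenyloxy-4'-(1,1-dimethylallyloxy)flavone | COc1c(-c2ccc(OC(C)(C)C=C)c(OCOC)c2)oc2cc(OCOC)cc(OCC=C(C)C)c2c1=O
A3 | alternative 2 | 5-hydroxy-3-methoxy-7-(triisopropylsilyloxy)-8-prenyl-2-[3,4-bis(methoxymethoxy)-5-prenylphenyl]chromen-4-one | COc1c(-c2cc(OCOC)c(OCOC)c(CC=C(C)C)c2)oc2c(CC=C(C)C)c(O[Si](C(C)C)(C(C)C)C(C)C)cc(O)c2c1=O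
A4 | alternative 2 | 6-(2-diazo-5-methylhex-4-enoyl)-3-methoxy-2-[3,4-bis(methoxymethoxy)-5-prenylphenyl]-4H-pyran-4-one | COc1c(-c2cc(OCOC)c(OCOC)c(CC=C(C)C)c2)oc(C(=O)C(=[N+]=[N-])CC=C(C)C)cc1=O
A5 | alternative 2 | (triisopropylsilyloxy)acetylene | C#CO[Si](C(C)C)(C(C)C)C(C)C
A6 | alternative 3 | 3-methoxy-5,7-bis(methoxymethoxy)-8-prenyl-2-[3,4-bis(methoxymethoxy)-5-prenylphenyl]chromen-4-one (identical with 23) | COc1c(-c2cc(OCOC)c(OCOC)c(CC=C(C)C)c2)oc2c(CC=C(C)C)c(OCOC)cc(OCOC)c2c1=O
A7 | alternative 3 | methyl (E)-3-[2-iodo-3,5-bis(methoxymethoxy)-6-prenylphenoxy]-2-methoxy-3-[3,4-bis(methoxymethoxy)-5-prenylphenyl]prop-2-enoate | COC(=O)/C(OC)=C(\Oc1c(I)c(OCOC)cc(OCOC)c1CC=C(C)C)c1cc(OCOC)c(OCOC)c(CC=C(C)C)c1
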